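**Retrosynthetic overview**
- Feature: in each benzene ring (C1 axis carbon, C2 OH, C3 acetyl, C4 OMe, C5 methyl, C6 OMe) oxygen sits on C2, C4 and C6, the alternating pattern of a folded polyketide. The axis C1–C1' can therefore be read as the central CH2–CH2 bond of a linear twelve-carbon chain. The segment C4(OMe)–C5(Me)–C6(O) maps onto C4–C3–C2 of a 4-methoxy-3-methyl-2-pyrone.
- Contortin 16 ⇒ diacetyl tetraol 15 (O-methylation of the 6,6'-hydroxyls) ⇒ tetraol 13 (C-acetylation at C3/C3').
- 13 ⇒ ethane-bridged bis-pyrone 10 by cutting C1–C6 and C1'–C6'. Both carbocycles (ring A, then ring B) are made in one pot from the two pyrone rings, so no aryl–aryl coupling is needed.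
- 10 ⇒ two molecules of pyrone 8 (oxidative coupling at the 6-methyl carbon) ⇒ triacetic acid lactone 1 (C3-methylation, O-methylation).

Key step: step 5

Assumption: the SMILES carries no axial descriptor, so the C1–C1' axis is made as the racemate. Arene positions are numbered C1–C6 as in the overview throughout.

**Step 1**
Reactants: 1 triacetic acid lactone (4-hydroxy-6-methyl-2H-pyran-2-one); 2 formaldehyde; 3 thiophenol
Product: 5 4-hydroxy-6-methyl-3-[(phenylsulfanyl)methyl]-2H-pyran-2-one, via exocyclic enone 4 (not isolated)
Conditions: 37% aq. CH2O, PhSH, piperidine (cat.), AcOH (cat.), EtOH, reflux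
Reagents that add atoms: formaldehyde (C=O); thiophenol (Sc1ccccc1)
Why: Knoevenagel condensation at the nucleophilic pyrone C3 gives enone 4, which the soft thiol should capture by thia-Michael addition before a second lactone molecule can add, so the methylene-bis-lactone pathway is closed; no stereocentre is formed.

**Step 2**
Reactants: 5 4-hydroxy-6-methyl-3-[(phenylsulfanyl)methyl]-2H-pyran-2-one
Product: 6 4-hydroxy-3,6-dimethyl-2H-pyran-2-one
Conditions: Raney Ni (deactivated in refluxing acetone), EtOH, reflux
Reagents that add atoms: none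
Why: Raney-nickel hydrogenolytic desulfurisation cleaves the C–S bonds and leaves the C3 methyl group, and the deactivated metal should spare the pyrone double bonds.

**Step 3**
Reactants: 6 4-hydroxy-3,6-dimethyl-2H-pyran-2-one; 7 dimethyl sulfate
Product: 8 4-methoxy-3,6-dimethyl-2H-pyran-2-one
Conditions: Me2SO4 (1.2 equiv), K2CO3, acetone, reflux
Reagents that add atoms: dimethyl sulfate (COS(=O)(=O)OC)
Why: Williamson-type O-alkylation of the vinylogous acid with a hard methylating agent and K2CO3 in acetone should go to the 4-oxygen and give the 4-methoxy-2-pyrone rather than the 2-methoxy-4-pyrone isomer.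

**Step 4**
Reactants: 8 4-methoxy-3,6-dimethyl-2H-pyran-2-one (two molecules)
Product: 10 1,2-bis(4-methoxy-3-methyl-2-oxo-2H-pyran-6-yl)ethane, via lithiated pyrone 9 (not isolated)
Conditions: LDA (1.05 equiv), THF, −78 °C; then anhydrous CuCl2 (1.1 equiv), DMF, −78 °C → rt
Reagents that add atoms: none
Why: LDA removes a proton from the 6-methyl group (vinylogous to the lactone carbonyl, with pyrone C3 blocked by methyl), and one-electron oxidation of extended enolate 9 by divalent copper gives a pyronylmethyl radical that should dimerise at its unhindered exocyclic carbon, as in the CuCl2 oxidative homocoupling of lithium enolates.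

**Step 5**
Reactants: 10 1,2-bis(4-methoxy-3-methyl-2-oxo-2H-pyran-6-yl)ethane
Product: 13 2,2',6,6'-tetrahydroxy-4,4'-dimethoxy-5,5'-dimethylbiphenyl, via ring-opened diketo diester 11 (not isolated), via monoaryl keto ester 12 (not isolated)
Conditions: NaOMe (30 wt% in MeOH, 12 equiv), dry degassed MeOH, Ar, sealed autoclave, 180 °C; then cold 1 M HCl to pH 4
Reagents that add atoms: none
Why: Attack of methoxide on the carbonyl carbon of each pyrone cleaves the acyl–oxygen bond, so each half becomes a methyl (E)-3-methoxy-2-methylenoate whose ketone is set free directly as its conjugated dienolate (11); a small equilibrium share of the bridge-side enolate then attacks the ester through C1, methoxide leaves and the cyclohexenedione enolises to a resorcinolate, first at one end (12) and then, through the now benzylic C1', at the other. The closest known reaction type is the hot NaOMe/MeOH rearrangement of 4-methoxy-6-methyl-2-pyrone into phloroglucinol monomethyl ether, a lactone opening followed by a Dieckmann-type Claisen closure. Ring A (bond C1–C6) and ring B (bond C1'–C6') each close in the 6-(enolendo)-exo-trig mode, which is geometrically possible because the former ring double bond emerges with the CO2Me group and the CH2C(O) arm cis to each other. No stereocentre is created and, with nothing chiral present, the tetra-ortho-substituted axis should form as a racemate. The step needs C-acylation at C1/C1' rather than a five-membered aldol closure of C3 onto the C2' carbonyl or attack of a ring A phenoxide on the second ketone or pyrone; lactone opening is fast and reversible compared with the closure, so both ends must be expected to be open, and the safeguard is the acidity of the C3/C3' methylenes, which in a large excess of concentrated methoxide keeps both ketones stored as dienolates that are not aldol acceptors. For the C3 carbanion the only ester within reach would give a four-membered ring, and each Claisen closure is drawn out of the equilibria by aromatisation to a phenoxide.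

**Step 6**
Reactants: 13 2,2',6,6'-tetrahydroxy-4,4'-dimethoxy-5,5'-dimethylbiphenyl; 14 acetic anhydride
Product: 15 3,3'-diacetyl-2,2',6,6'-tetrahydroxy-4,4'-dimethoxy-5,5'-dimethylbiphenyl
Conditions: Ac2O (2.4 equiv), BF3·OEt2 (excess), 0 → 45 °C; then aq. NaOAc, MeOH, 50 °C
Reagents that add atoms: acetic anhydride (CC(=O)OC(C)=O)
Why: Friedel–Crafts C-acylation (direct, or by O-acylation and Fries shift) can only reach C3 and C3', the sole unsubstituted ring carbons, each activated by an ortho OH, an ortho OMe and a para OH, and the new acyl group deactivates each ring against further attack.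

**Step 7**
Reactants: 15 3,3'-diacetyl-2,2',6,6'-tetrahydroxy-4,4'-dimethoxy-5,5'-dimethylbiphenyl; 7 dimethyl sulfate
Product: 16 contortin (3,3'-diacetyl-2,2'-dihydroxy-4,4',6,6'-tetramethoxy-5,5'-dimethylbiphenyl, racemic axis)
Conditions: Me2SO4 (2.1 equiv), K2CO3 (2.5 equiv), acetone, reflux
Reagents that add atoms: dimethyl sulfate (COS(=O)(=O)OC)
Why: Williamson O-methylation under weak base should pick the 6,6'-hydroxyls, which are para to the acetyl groups (more acidic) and unchelated, while the 2,2'-hydroxyls are held in six-membered hydrogen bonds to the acetyl carbonyls, provided the sulfate is limited to about two equivalents; the axis stays racemic.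

**Compound list**
1 | triacetic acid lactone (4-hydroxy-6-methyl-2H-pyran-2-one) | CC1=CC(O)=CC(=O)O1 | starting material
2 | formaldehyde | C=O | starting material
3 | thiophenol | Sc1ccccc1 | starting material
4 | 6-methyl-3-methylidene-2H-pyran-2,4(3H)-dione | CC1=CC(=O)C(=C)C(=O)O1 | intermediate (not isolated)
5 | 4-hydroxy-6-methyl-3-[(phenylsulfanyl)methyl]-2H-pyran-2-one | CC1=CC(O)=C(CSc2ccccc2)C(=O)O1 | intermediate
6 | 4-hydroxy-3,6-dimethyl-2H-pyran-2-one | CC1=CC(O)=C(C)C(=O)O1 | intermediate
7 | dimethyl sulfate | COS(=O)(=O)OC | starting material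
8 | 4-methoxy-3,6-dimethyl-2H-pyran-2-one | COC1=C(C)C(=O)OC(C)=C1 | intermediate
9 | [(4-methoxy-3-methyl-2-oxo-2H-pyran-6-yl)methyl]lithium | [Li]CC1=CC(OC)=C(C)C(=O)O1 | intermediate (not isolated)
10 | 1,2-bis(4-methoxy-3-methyl-2-oxo-2H-pyran-6-yl)ethane | COC1=C(C)C(=O)OC(CCC2=CC(OC)=C(C)C(=O)O2)=C1 | intermediate (key-step precursor)
11 | dimethyl (2E,10E)-3,10-dimethoxy-2,11-dimethyl-5,8-dioxododeca-2,10-dienedioate, present as its disodium bis-dienolate | COC(=O)/C(C)=C(/OC)CC(=O)CCC(=O)C/C(OC)=C(/C)C(=O)OC | intermediate (not isolated)
12 | methyl (2E)-6-(2,6-dihydroxy-4-methoxy-3-methylphenyl)-3-methoxy-2-methyl-5-oxohex-2-enoate, present as its sodium salt | COC(=O)/C(C)=C(/OC)CC(=O)Cc1c(O)cc(OC)c(C)c1O | intermediate (not isolated)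
13 | 2,2',6,6'-tetrahydroxy-4,4'-dimethoxy-5,5'-dimethylbiphenyl (lowest-locant name: 4,4'-dimethoxy-3,3'-dimethylbiphenyl-2,2',6,6'-tetrol) | COc1cc(O)c(-c2c(O)cc(OC)c(C)c2O)c(O)c1C | intermediate (key-step product)
14 | acetic anhydride | CC(=O)OC(C)=O | starting material
15 | 3,3'-diacetyl-2,2',6,6'-tetrahydroxy-4,4'-dimethoxy-5,5'-dimethylbiphenyl | COc1c(C(C)=O)c(O)c(-c2c(O)c(C(C)=O)c(OC)c(C)c2O)c(O)c1C | intermediate
16 | contortin | COc1c(C)c(OC)c(-c2c(O)c(C(C)=O)c(OC)c(C)c2OC)c(O)c1C(C)=O | target

**Totals**
Total step count: 7. Longest linear sequence: 7 steps (1 → 16).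

**Steps most likely to fail**

1. Step 5.
   - What may go wrong:
     - five-membered aldol closure across the 1,4-dicarbonyl unit once both lactones are open;
     - capture of the second ketone or pyrone by an ortho-phenoxide of ring A, followed by dehydration on work-up;
     - SN2 loss of the vinylogous-ester methyl groups;
     - ester saponification by traces of water at 180 °C.
   - Fallback: it sets out from 8 and comes back at 13, and the axis is made by a classical aryl–aryl coupling. Pyrone 8 alone is heated with NaOMe in MeOH at 180 °C. This is the single-ring rearrangement, with no second carbonyl nearby, and gives 5-methoxy-4-methylbenzene-1,3-diol F1. MOMCl and i-Pr2NEt in CH2Cl2 give 1-methoxy-3,5-bis(methoxymethoxy)-2-methylbenzene F2. n-BuLi in THF at 0 °C removes the proton between the two MOM ethers (directed ortho-metalation) to give [4-methoxy-2,6-bis(methoxymethoxy)-3-methylphenyl]lithium F3. Iodine converts this into 2-iodo-5-methoxy-1,3-bis(methoxymethoxy)-4-methylbenzene F4. Ullmann homocoupling with activated Cu powder in DMF at 140 °C gives 4,4'-dimethoxy-2,2',6,6'-tetrakis(methoxymethoxy)-5,5'-dimethylbiphenyl F5. HCl in MeOH at rt then removes the four acetals to give 13.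

2. Step 4.
   - What may go wrong:
     - sluggish electron transfer;
     - chlorination of the anion by CuCl2;
     - over-oxidation of the new bridge;
     - addition of the anion to the lactone carbonyl of unreacted pyrone.
   - Fallback: it sets out from 9 and comes back at 10, and the oxidative coupling is replaced by a polar alkylation. One portion of 9 is added inversely to BrCCl2CCl2Br in THF at −78 °C to give 6-(bromomethyl)-4-methoxy-3-methyl-2H-pyran-2-one F6. A second portion of 9 is then alkylated with this bromide (THF/DMPU, −78 → 0 °C, SN2) to give 10.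

3. Step 6.
   - What may go wrong:
     - acid-promoted cyclodehydration between ortho-hydroxyls of the two rings (furan ring closure across the axis);
     - incomplete acylation of the second ring.
   - Fallback: it sets out from 13 and comes back at 15, with all phenols masked before any Lewis acid is used. Ac2O, pyridine and DMAP give 2,2',6,6'-tetraacetoxy-4,4'-dimethoxy-5,5'-dimethylbiphenyl F7. A Fries rearrangement with TiCl4 in 1,2-dichloroethane at 60 °C moves the 2,2'-acetyl groups to the free ortho carbons C3/C3'. This gives 3,3'-diacetyl-6,6'-diacetoxy-2,2'-dihydroxy-4,4'-dimethoxy-5,5'-dimethylbiphenyl F8. K2CO3 in MeOH at rt cleaves the remaining aryl acetates to give 15.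

**Further compounds**
F1 | step 5 | 5-methoxy-4-methylbenzene-1,3-diol | COc1cc(O)cc(O)c1C
F2 | step 5 | 1-methoxy-3,5-bis(methoxymethoxy)-2-methylbenzene | COCOc1cc(OC)c(C)c(OCOC)c1
F3 | step 5 | [4-methoxy-2,6-bis(methoxymethoxy)-3-methylphenyl]lithium | [Li]c1c(OCOC)cc(OC)c(C)c1OCOC
F4 | step 5 | 2-iodo-5-methoxy-1,3-bis(methoxymethoxy)-4-methylbenzene | COCOc1cc(OC)c(C)c(OCOC)c1I
F5 | step 5 | 4,4'-dimethoxy-2,2',6,6'-tetrakis(methoxymethoxy)-5,5'-dimethylbiphenyl | COCOc1cc(OC)c(C)c(OCOC)c1-c1c(OCOC)cc(OC)c(C)c1OCOC
F6 | step 4 | 6-(bromomethyl)-4-methoxy-3-methyl-2H-pyran-2-one | COC1=C(C)C(=O)OC(CBr)=C1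
F7 | step 6 | 2,2',6,6'-tetraacetoxy-4,4'-dimethoxy-5,5'-dimethylbiphenyl | COc1cc(OC(C)=O)c(-c2c(OC(C)=O)cc(OC)c(C)c2OC(C)=O)c(OC(C)=O)c1C
F8 | step 6 | 3,3'-diacetyl-6,6'-diacetoxy-2,2'-dihydroxy-4,4'-dimethoxy-5,5'-dimethylbiphenyl | COc1c(C(C)=O)c(O)c(-c2c(O)c(C(C)=O)c(OC)c(C)c2OC(C)=O)c(OC(C)=O)c1C
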